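The side chain is cut at two bonds at once: benzene-ring carbon to benzylic C1, and acetoxy-bearing C2 to C3. C2 is flanked by two near-identical methylenes (C1 and C3), so a ketone reduction is avoided. Instead a vinyl unit (C1–C2) is inserted between an aryl triflate and an undecyl nucleophile by enantioselective palladium-catalysed conjunctive coupling. This forms both bonds and a C2–B stereocentre, later oxidised to C2–O with retention. The precursor is the lithium ate complex of vinylboronic pinacol ester and 11-(benzyloxy)undecyllithium. Both hydroxyls travel as benzyl ethers, so one hydrogenolysis ends the route, and KOTf removes the iodide left by lithium–iodine exchange.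

Key step: step 5

Assumption: the (Rp,Rp) antipode of the ferrocenyl bisphosphine named in step 5 is taken to give the (R)-boronate, by analogy with the sense of induction recalled for its (Sp,Sp) mirror image. The sense should be confirmed on the secondary alcohol from step 6 (chiral HPLC, MTPA esters), and the mirror-image ligand, also commercial, used if it proves opposite.

Step 1
Reactants: 1 11-bromoundecan-1-ol
Product: 2 benzyl 11-bromoundecyl ether
Conditions: BnOC(=NH)CCl3 (1.3 equiv), TfOH (5 mol %), CH2Cl2/cyclohexane, 0 °C to rt
Reagents that add atoms: benzyl 2,2,2-trichloroacetimidate, ClC(Cl)(Cl)C(=N)OCc1ccccc1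
Why: Acid-catalysed O-benzylation with a trichloroacetimidate etherifies the primary alcohol without any base, so no alkoxide is formed that could attack the primary bromide.

Step 2
Reactants: 2 benzyl 11-bromoundecyl ether
Product: 3 benzyl 11-iodoundecyl ether
Conditions: NaI (3 equiv), acetone, reflux
Reagents that add atoms: sodium iodide, [Na+].[I-]
Why: Finkelstein halide exchange is driven by precipitation of NaBr from acetone and supplies the primary iodide needed for clean lithium–iodine exchange.

Step 3
Reactants: 4 5-methoxyresorcinol (5-methoxybenzene-1,3-diol)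
Product: 5 3-(benzyloxy)-5-methoxyphenol
Conditions: 4 (2 equiv), BnBr (1 equiv), K2CO3 (1 equiv), DMF, rt; excess 4 recovered
Reagents that add atoms: benzyl bromide, BrCc1ccccc1
Why: Williamson etherification of the diol, whose two hydroxyls are equivalent, should favour the mono-ether when the diol is in excess over base and benzyl bromide.

Step 4
Reactants: 5 3-(benzyloxy)-5-methoxyphenol
Product: 6 3-(benzyloxy)-5-methoxyphenyl trifluoromethanesulfonate
Conditions: Tf2O (1.2 equiv), pyridine (2 equiv), CH2Cl2, 0 °C
Reagents that add atoms: trifluoromethanesulfonic anhydride, O=S(=O)(OS(=O)(=O)C(F)(F)F)C(F)(F)F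
Why: O-Sulfonylation of the one free phenol with triflic anhydride and pyridine is a standard aryl triflate synthesis and touches neither ether.

Step 5
Reactants: 3 benzyl 11-iodoundecyl ether; 7 vinylboronic acid pinacol ester (2-ethenyl-4,4,5,5-tetramethyl-1,3,2-dioxaborolane); 6 3-(benzyloxy)-5-methoxyphenyl trifluoromethanesulfonate
Product: 10 (R)-2-{13-(benzyloxy)-1-[3-(benzyloxy)-5-methoxyphenyl]tridecan-2-yl}-4,4,5,5-tetramethyl-1,3,2-dioxaborolane, via 11-(benzyloxy)undecyllithium 8 (not isolated), via lithium alkyl(vinyl)pinacolatoborate 9 (not isolated)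
Conditions: 3 (1.0 equiv), t-BuLi (2.0 equiv), Et2O/pentane, −78 °C; 7 (1.0 equiv), −78 °C to rt; evaporate, THF; KOTf (2 equiv), 6 (1.1 equiv), Pd(OAc)2 (2 mol %), (Rp,Rp)-1,1'-bis[bis(4-methoxy-3,5-dimethylphenyl)phosphino]-2,2'-bis[(S)-α-(dimethylamino)benzyl]ferrocene (2.4 mol %), THF, 60 °C
Reagents that add atoms: tert-butyllithium, [Li]C(C)(C)C (its lithium ends in 8 and 9, not in 10)
Why: Lithium–iodine exchange (the second equivalent of t-BuLi destroys the t-BuI formed) gives primary alkyllithium 8, which adds to the vacant boron orbital of 7 to give four-coordinate borate 9, and KOTf then takes the iodide out as KI so that it cannot occupy the cationic palladium. Zerovalent palladium, formed in the flask from Pd(OAc)2 and the bisphosphine, inserts into the aryl C–O bond of 6; the cationic divalent arylpalladium binds the vinyl group of 9, the undecyl group shifts from boron to the boron-bearing carbon anti to palladium while palladium bonds to the terminal carbon, and reductive elimination forms the aryl–C1 bond and returns zerovalent palladium. The closest known reaction type is the enantioselective palladium-catalysed conjunctive cross-coupling of alkyllithium-derived vinylboron ate complexes with aryl triflates by a metal-induced 1,2-metallate shift, and no ring is closed. The single new stereocentre, C2, is set by the alkene face that the ligand-bound arylpalladium takes, the migrating carbon arriving on the opposite face; the achiral substrate has no bias, so control rests on the (Rp,Rp) bisphosphine, which is expected to give (R). The step needs the metallate shift to outpace direct Suzuki-type transfer of the vinyl or alkyl group to palladium, which the wide-bite-angle ligand, the weakly coordinating triflate counter-ion and the removal of halide secure; regiochemistry is inherent, since the alkyl group can only migrate to the boron-bearing carbon. Benzyl ethers, the aryl methyl ether and the product boronate are inert under these neutral conditions.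

Step 6
Reactants: 10 (R)-2-{13-(benzyloxy)-1-[3-(benzyloxy)-5-methoxyphenyl]tridecan-2-yl}-4,4,5,5-tetramethyl-1,3,2-dioxaborolane
Product: 11 (R)-13-(benzyloxy)-1-[3-(benzyloxy)-5-methoxyphenyl]tridecan-2-ol
Conditions: 30% aq. H2O2, 3 M aq. NaOH, THF, 0 °C to rt
Reagents that add atoms: hydrogen peroxide, OO
Why: Alkaline peroxide oxidation of the boronate moves C2 from boron to oxygen by a 1,2-shift with retention, so the C–B stereocentre should become the (R)-carbinol unchanged.

Step 7
Reactants: 11 (R)-13-(benzyloxy)-1-[3-(benzyloxy)-5-methoxyphenyl]tridecan-2-ol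
Product: 12 (R)-13-(benzyloxy)-1-[3-(benzyloxy)-5-methoxyphenyl]tridecan-2-yl acetate
Conditions: Ac2O, pyridine, DMAP (cat.), CH2Cl2, rt
Reagents that add atoms: acetic anhydride, CC(=O)OC(C)=O
Why: DMAP-catalysed acyl transfer esterifies the only free hydroxyl and does not touch the C2–O bond, so the configuration is kept.

Step 8
Reactants: 12 (R)-13-(benzyloxy)-1-[3-(benzyloxy)-5-methoxyphenyl]tridecan-2-yl acetate
Product: 13 (R)-13-hydroxy-1-(3-hydroxy-5-methoxyphenyl)tridecan-2-yl acetate (CNP0164512.1)
Conditions: H2 (1 atm), Pd(OH)2/C, EtOAc/EtOH, rt
Reagents that add atoms: none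
Why: Heterogeneous catalytic hydrogenolysis should cleave both benzylic C–O bonds (aryl and alkyl benzyl ether) under neutral conditions, while the acetate on homobenzylic C2 and the aryl methyl ether are inert.

Compound list
1 | 11-bromoundecan-1-ol | OCCCCCCCCCCCBr | starting material
2 | benzyl 11-bromoundecyl ether | BrCCCCCCCCCCCOCc1ccccc1 | intermediate
3 | benzyl 11-iodoundecyl ether | ICCCCCCCCCCCOCc1ccccc1 | intermediate
4 | 5-methoxyresorcinol (5-methoxybenzene-1,3-diol) | COc1cc(O)cc(O)c1 | starting material
5 | 3-(benzyloxy)-5-methoxyphenol | COc1cc(O)cc(OCc2ccccc2)c1 | intermediate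
6 | 3-(benzyloxy)-5-methoxyphenyl trifluoromethanesulfonate | COc1cc(OCc2ccccc2)cc(OS(=O)(=O)C(F)(F)F)c1 | intermediate
7 | vinylboronic acid pinacol ester (2-ethenyl-4,4,5,5-tetramethyl-1,3,2-dioxaborolane) | C=CB1OC(C)(C)C(C)(C)O1 | starting material
8 | 11-(benzyloxy)undecyllithium | [Li]CCCCCCCCCCCOCc1ccccc1 | intermediate
9 | lithium 2-[11-(benzyloxy)undecyl]-2-ethenyl-4,4,5,5-tetramethyl-1,3,2-dioxaborolan-2-uide (ate complex) | [Li+].C=C[B-]1(CCCCCCCCCCCOCc2ccccc2)OC(C)(C)C(C)(C)O1 | intermediate
10 | (R)-2-{13-(benzyloxy)-1-[3-(benzyloxy)-5-methoxyphenyl]tridecan-2-yl}-4,4,5,5-tetramethyl-1,3,2-dioxaborolane | COc1cc(OCc2ccccc2)cc(C[C@@H](CCCCCCCCCCCOCc2ccccc2)B2OC(C)(C)C(C)(C)O2)c1 | intermediate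
11 | (R)-13-(benzyloxy)-1-[3-(benzyloxy)-5-methoxyphenyl]tridecan-2-ol | COc1cc(OCc2ccccc2)cc(C[C@@H](CCCCCCCCCCCOCc2ccccc2)O)c1 | intermediate
12 | (R)-13-(benzyloxy)-1-[3-(benzyloxy)-5-methoxyphenyl]tridecan-2-yl acetate | COc1cc(OCc2ccccc2)cc(C[C@@H](CCCCCCCCCCCOCc2ccccc2)OC(C)=O)c1 | intermediate
13 | (R)-13-hydroxy-1-(3-hydroxy-5-methoxyphenyl)tridecan-2-yl acetate | COc1cc(O)cc(C[C@@H](CCCCCCCCCCCO)OC(C)=O)c1 | target

Total step count: 8.
Longest linear sequence: 6 steps (steps 1, 2, 5, 6, 7, 8; the arene branch through steps 3, 4, 5, 6, 7, 8 is equally long).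

Steps most likely to fail

Step 5. Iodide left from the lithium–iodine exchange may not be removed completely by KOTf; it would then bind the cationic arylpalladium and stall the metallate shift. Any t-BuLi in excess would also divert 7 into a tert-butyl borate. The fallback builds the same ate complex without halide. It sets out from bromide 2, which is borylated (B2pin2, CuI cat., PPh3, LiOMe, DMF, rt; copper-catalysed borylation of a primary alkyl bromide) to 2-[11-(benzyloxy)undecyl]-4,4,5,5-tetramethyl-1,3,2-dioxaborolane F1. Halide-free vinyllithium F2, prepared from Sn(CH=CH2)4 and n-BuLi in pentane and washed free of tin by-product, is added to F1 in Et2O at −78 °C to rt. This gives borate 9, where the route is rejoined; the coupling with 6 then runs as in step 5 with KOTf left out.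

Step 3. Alkylation of a diol with two equivalent hydroxyls is statistical, so bis-benzylation and some C-benzylation of the electron-rich ring may erode the mass return even with excess 4. The fallback removes the statistical event. From 4, both hydroxyls are triflated (Tf2O, pyridine, CH2Cl2, 0 °C) to 5-methoxy-1,3-phenylene bis(trifluoromethanesulfonate) F3. One sulfonate is then cleaved with Et4NOH (2 equiv, dioxane, rt) to give 3-hydroxy-5-methoxyphenyl trifluoromethanesulfonate F4; the phenoxide formed should deactivate the second sulfonate towards hydroxide. Benzylation (BnBr, K2CO3, acetone, rt) gives triflate 6, where the route is rejoined, bypassing 5.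

Step 8. The aryl benzyl ether should cleave quickly, but hydrogenolysis of the primary alkyl benzyl ether may stall, for instance through catalyst poisoning by traces of iodide or phosphine carried from step 5. Forcing it with acid or long reaction times would invite solvolysis of the acetate. The fallback replaces reductive by Lewis-acid cleavage: from 12, BCl3 with pentamethylbenzene as benzyl-cation scavenger (CH2Cl2, −78 °C) should remove both benzyl groups and spare the acetate and the aryl methyl ether, arriving directly at 13 (no new compound, F0).

Further compounds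
F1 | step 5 | 2-[11-(benzyloxy)undecyl]-4,4,5,5-tetramethyl-1,3,2-dioxaborolane | CC1(C)OB(CCCCCCCCCCCOCc2ccccc2)OC1(C)C
F2 | step 5 | vinyllithium | [Li]C=C
F3 | step 3 | 5-methoxy-1,3-phenylene bis(trifluoromethanesulfonate) | COc1cc(OS(=O)(=O)C(F)(F)F)cc(OS(=O)(=O)C(F)(F)F)c1
F4 | step 3 | 3-hydroxy-5-methoxyphenyl trifluoromethanesulfonate | COc1cc(O)cc(OS(=O)(=O)C(F)(F)F)c1
F0 | step 8 | none | none
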